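Ring B of the target carries the C17 carboxyl on C8 and the C11 side-chain carbon on C9 as a vicinal trans pair next to quaternary C10. That pattern is the imprint of a fumarate added across a ring A diene, so ring B is cut at C7–C8 and C9–C10. One Et2AlCl-promoted Diels–Alder reaction of the ring A 2-siloxydiene 4 (C7=C6–C5=C10) with the chiral fumaroyl imide 8 (C8=C9) closes ring B and sets C8, C9 and C10, with C17 and C11 already differentiated. The fumarate ester is tert-butyl, so both acids are released by acid at the end and the β,γ-unsaturated C17 acid never meets base.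

Key step: step 5

Remark on the chemistry: atoms carry labdane numbers (ring A = C1–C5 and C10; ring B = C5–C10; C18/C19 on C4, C20 on C10, C17 on C8, C11–C16 in the side chain). The target is (5R,8S,9R,10S,13E): H5 trans to C20, C11 cis to C20, C17 trans to C11. In the naphthalene names, position 1 = C9, 2 = C8, 4a = C5, 8a = C10.

Design choices: the auxiliary is removed while C6 is still masked as its silyl enol ether, so the later ketone enolisation meets no imide. The iodo enoate is coupled with its hydroxyl free, so no silyl group has to be put on and taken off.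

Step 1
Reactants: 1 β-cyclocitral (2,6,6-trimethylcyclohex-1-ene-1-carbaldehyde)
Product: 2 1-(2,6,6-trimethylcyclohex-1-en-1-yl)ethan-1-ol (racemic)
Conditions: MeMgBr, Et2O, 0 °C; aq. NH4Cl
Reagents that add atoms: methylmagnesium bromide, C[Mg]Br
Why: Grignard 1,2-addition to the hindered, unenolisable enal gives the secondary allylic alcohol; its new stereocentre is racemic and is erased in step 2.

Step 2
Reactants: 2 1-(2,6,6-trimethylcyclohex-1-en-1-yl)ethan-1-ol
Product: 3 1-(2,6,6-trimethylcyclohex-1-en-1-yl)ethan-1-one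
Conditions: Dess–Martin periodinane, CH2Cl2, rt
Reagents that add atoms: none
Why: Dess–Martin oxidation converts the secondary allylic alcohol into the methyl ketone under neutral conditions without moving the tetrasubstituted ring alkene; no stereocentre is involved.

Step 3
Reactants: 3 1-(2,6,6-trimethylcyclohex-1-en-1-yl)ethan-1-one
Product: 4 tert-butyldimethyl{[1-(2,6,6-trimethylcyclohex-1-en-1-yl)ethenyl]oxy}silane
Conditions: TBSOTf, Et3N, CH2Cl2, 0 °C
Reagents that add atoms: tert-butyldimethylsilyl trifluoromethanesulfonate, CC(C)(C)[Si](C)(C)OS(=O)(=O)C(F)(F)F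
Why: Soft enolisation (silyl triflate plus amine) removes a proton from the acetyl methyl group, the only accessible α-position of this twisted enone, and O-silylation gives the cross-conjugated 2-siloxydiene with C7 as its nucleophilic terminus.

Step 4
Reactants: 5 mono-tert-butyl fumarate ((E)-4-tert-butoxy-4-oxobut-2-enoic acid); 6 (S)-4-benzyloxazolidin-2-one
Product: 8 tert-butyl (E)-4-[(S)-4-benzyl-2-oxooxazolidin-3-yl]-4-oxobut-2-enoate, via mixed pivalic anhydride 7 (not isolated)
Conditions: PivCl, Et3N, THF, −20 °C; then 6, LiCl, −20 °C → rt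
Reagents that add atoms: none
Why: N-acylation of the oxazolidinone through the mixed pivalic anhydride (LiCl/Et3N soft acylation) occurs at the unhindered fumaroyl carbonyl and touches neither the E alkene, the tert-butyl ester nor the stereocentre of the auxiliary.

Step 5
Reactants: 4 tert-butyldimethyl{[1-(2,6,6-trimethylcyclohex-1-en-1-yl)ethenyl]oxy}silane; 8 tert-butyl (E)-4-[(S)-4-benzyl-2-oxooxazolidin-3-yl]-4-oxobut-2-enoate
Product: 9 tert-butyl (1R,2S,8aS)-1-[(S)-4-benzyl-2-oxooxazolidine-3-carbonyl]-4-[(tert-butyldimethylsilyl)oxy]-5,5,8a-trimethyl-1,2,3,5,6,7,8,8a-octahydronaphthalene-2-carboxylate (8S,9R,10S; C5=C6 silyl enol ether)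
Conditions: Et2AlCl (1.5 equiv), 4 (2 equiv), CH2Cl2, −78 → −30 °C; cold aq. NaHCO3/potassium sodium tartrate
Reagents that add atoms: none
Why: Et2AlCl turns imide 8 into a cationic aluminium chelate locked s-cis, and the siloxy-polarised diene 4 adds in a normal-demand, strongly asynchronous [4+2] in which the unhindered nucleophilic C7 bonds first to the carbon β to the chelated imide (C8) and C9 then bonds to C10, so C17 (ester) and C11 (imide) arrive differentiated. The closest known reaction type is the Lewis-acid-promoted, oxazolidinone-auxiliary-controlled Diels–Alder reaction of fumaroyl and acryloyl imides, together with cycloadditions of 1-vinyl-2,6,6-trimethylcyclohexene dienes. Ring B is closed as a six-membered carbocycle by the cycloaddition itself, both σ-bonds forming suprafacially on diene and dienophile. C9 (R) is set by the benzyl group of the auxiliary, which shields one face of the chelated dienophile; C8 (S) follows from the E geometry of the fumarate (8,9-trans); C10 (S) follows from the imide pointing away from the diene (exo), which puts C11 cis to the C10 methyl. The step therefore needs regio-, π-facial and exo selectivity: the first comes from the siloxy group, the second from the auxiliary, the third from the C4 gem-dimethyl group, which crowds the space under C5 where an endo imide would have to sit. The exo preference is the one assumption without close precedent and is where the route carries its risk.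

Step 6
Reactants: 9 Diels–Alder adduct (imide)
Product: 10 tert-butyl (1R,2S,8aS)-4-[(tert-butyldimethylsilyl)oxy]-1-(hydroxymethyl)-5,5,8a-trimethyl-1,2,3,5,6,7,8,8a-octahydronaphthalene-2-carboxylate
Conditions: LiBH4, MeOH (2 equiv), Et2O, 0 °C
Reagents that add atoms: none
Why: Reductive cleavage of the N-acyl oxazolidinone by LiBH4 reduces the activated exocyclic carbonyl C11 to the primary alcohol and releases the auxiliary, while the tert-butyl ester and the hindered silyl enol ether are inert to borohydride; no stereocentre changes.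

Step 7
Reactants: 10 C11 alcohol
Product: 11 tert-butyl (1R,2S,8aS)-4-[(tert-butyldimethylsilyl)oxy]-1-formyl-5,5,8a-trimethyl-1,2,3,5,6,7,8,8a-octahydronaphthalene-2-carboxylate
Conditions: SO3·pyridine, DMSO, i-Pr2NEt, CH2Cl2, 0 °C
Reagents that add atoms: none
Why: Parikh–Doering oxidation (activated DMSO, non-acidic) gives the aldehyde without cleaving the silyl enol ether, and C9 is not at risk because the equatorial formyl group trans to the C8 ester is the stable arrangement.

Step 8
Reactants: 11 C11 aldehyde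
Product: 12 tert-butyl (1R,2S,8aS)-4-[(tert-butyldimethylsilyl)oxy]-1-ethenyl-5,5,8a-trimethyl-1,2,3,5,6,7,8,8a-octahydronaphthalene-2-carboxylate
Conditions: Ph3PCH3Br, KOtBu, THF, 0 °C → rt
Reagents that add atoms: methyltriphenylphosphonium bromide, C[P+](c1ccccc1)(c1ccccc1)c1ccccc1.[Br-]
Why: Wittig methylenation with the non-stabilised ylide converts the hindered aldehyde into the C11=C12 vinyl group faster than it enolises C9, and the tert-butyl ester does not react with the ylide.

Step 9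
Reactants: 12 C9-vinyl silyl enol ether
Product: 14 tert-butyl (1R,2S,4aR,8aS)-1-ethenyl-5,5,8a-trimethyl-4-oxodecahydronaphthalene-2-carboxylate, via tetrabutylammonium enolate 13 (not isolated)
Conditions: Bu4NF, THF, 0 °C → rt; aq. NH4Cl
Reagents that add atoms: none
Why: Fluoride cleaves the Si–O bond and the C5=C6 enolate is protonated at C5 on the face opposite the axial C10 and C4 methyl groups, which gives the trans-fused ketone (5R); this is also the more stable ring fusion, so any cis isomer should equilibrate through the enolate under the basic conditions.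

Step 10
Reactants: 14 trans-fused 6-ketone
Product: 16 tert-butyl (1R,2R,4aR,8aS)-1-ethenyl-5,5,8a-trimethyl-4-{[(trifluoromethyl)sulfonyl]oxy}-1,2,4a,5,6,7,8,8a-octahydronaphthalene-2-carboxylate, via potassium enolate 15 (not isolated)
Conditions: KN(SiMe3)2, THF, −78 °C; PhNTf2, −78 → 0 °C
Reagents that add atoms: N-phenylbis(trifluoromethanesulfonimide), O=S(=O)(N(c1ccccc1)S(=O)(=O)C(F)(F)F)C(F)(F)F
Why: Kinetic deprotonation by the bulky amide base at −78 °C takes a C7 methylene proton and not the buried C5 methine, and O-sulfonylation of the C6=C7 enolate with PhNTf2 fixes the future alkene position as an enol triflate; C5 and C8 keep their configuration (the C8 descriptor changes only through priorities).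

Step 11
Reactants: 16 C6 enol triflate
Product: 17 tert-butyl (1R,2S,4aR,8aS)-1-ethenyl-5,5,8a-trimethyl-1,2,4a,5,6,7,8,8a-octahydronaphthalene-2-carboxylate
Conditions: Pd(OAc)2 (5 mol %), PPh3 (10 mol %), HCO2H, n-Bu3N, DMF, 60 °C
Reagents that add atoms: none
Why: Palladium-catalysed reduction of the enol triflate with formate (oxidative addition, formate-to-hydride exchange with loss of CO2, reductive elimination) replaces OTf by H and leaves the C6=C7 alkene where the triflate was; the weak amine base does not move it into conjugation with C17.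

Step 12
Reactants: 18 2-(prop-2-yn-1-yloxy)tetrahydro-2H-pyran (racemic THP ether of propargyl alcohol)
Product: 20 tert-butyl 4-[(tetrahydro-2H-pyran-2-yl)oxy]but-2-ynoate, via lithium acetylide 19 (not isolated)
Conditions: n-BuLi, THF, −78 °C; Boc2O, −78 → 0 °C
Reagents that add atoms: di-tert-butyl dicarbonate, CC(C)(C)OC(=O)OC(=O)OC(C)(C)C
Why: Deprotonation of the terminal alkyne and C-acylation of the acetylide with Boc2O gives the tert-butyl ynoate; the THP acetal is stable to base.

Step 13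
Reactants: 20 tert-butyl 4-[(tetrahydro-2H-pyran-2-yl)oxy]but-2-ynoate
Product: 21 tert-butyl 4-hydroxybut-2-ynoate
Conditions: PPTS (cat.), MeOH, 40 °C
Reagents that add atoms: none
Why: Acid-catalysed transacetalisation to methanol removes the THP group under conditions too mild to cleave the tert-butyl ester.

Step 14
Reactants: 21 tert-butyl 4-hydroxybut-2-ynoate
Product: 22 tert-butyl (Z)-4-hydroxy-3-iodobut-2-enoate
Conditions: LiI, AcOH, MeCN, 70 °C
Reagents that add atoms: lithium iodide, [Li+].[I-]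
Why: Conjugate hydroiodination of the ynoate places iodide at C3 and the proton anti at C2, which gives the Z β-iodo enoate (iodine cis to the ester, CH2OH trans to it, so lactonisation is impossible).

Step 15
Reactants: 17 ring B diene with C9 vinyl; 22 tert-butyl (Z)-4-hydroxy-3-iodobut-2-enoate
Product: 24 tert-butyl (1R,2S,4aR,8aS)-1-[(3E)-5-tert-butoxy-3-(hydroxymethyl)-5-oxopent-3-en-1-yl]-5,5,8a-trimethyl-1,2,4a,5,6,7,8,8a-octahydronaphthalene-2-carboxylate, via B-alkyl-9-BBN borane 23 (not isolated)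
Conditions: 9-BBN, THF, 0 °C → rt; then aq. Cs2CO3, 22, Pd(dppf)Cl2 (5 mol %), AsPh3, DMF, rt
Reagents that add atoms: none
Why: 9-BBN adds anti-Markovnikov to the monosubstituted vinyl group far faster than to the hindered cis-disubstituted ring alkene, and the B-alkyl Suzuki–Miyaura coupling of the borane with the iodo enoate proceeds with retention of alkene geometry, giving the 13E alkene with C12 cis to the ester; the free hydroxyl and both tert-butyl esters tolerate the aqueous carbonate.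

Step 16
Reactants: 24 C16 alcohol, di-tert-butyl ester
Product: 25 tert-butyl (1R,2S,4aR,8aS)-1-[(3E)-3-(acetoxymethyl)-5-tert-butoxy-5-oxopent-3-en-1-yl]-5,5,8a-trimethyl-1,2,4a,5,6,7,8,8a-octahydronaphthalene-2-carboxylate
Conditions: Ac2O, pyridine, DMAP (cat.), CH2Cl2, 0 °C → rt
Reagents that add atoms: acetic anhydride, CC(=O)OC(C)=O
Why: DMAP-catalysed acetylation esterifies the only hydroxyl group (C16) and affects nothing else.

Step 17
Reactants: 25 C16 acetate, di-tert-butyl ester
Product: 26 (1R,2S,4aR,8aS)-1-[(3E)-3-(acetoxymethyl)-4-carboxybut-3-en-1-yl]-5,5,8a-trimethyl-1,2,4a,5,6,7,8,8a-octahydronaphthalene-2-carboxylic acid (CNP0108723.1)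
Conditions: CF3CO2H/CH2Cl2 (1:4), 0 °C → rt
Reagents that add atoms: none
Why: Acidolysis of both tert-butyl esters (loss of the tert-butyl cation as isobutene) frees the C15 and C17 acids without base, so the β,γ-unsaturated C17 acid keeps its C8 configuration and its alkene position, and the primary allylic acetate, deactivated by the conjugated carboxyl, should be stable to trifluoroacetic acid.

Compound list
1 | β-cyclocitral | CC1=C(C=O)C(C)(C)CCC1 | starting material
2 | 1-(2,6,6-trimethylcyclohex-1-en-1-yl)ethan-1-ol (racemic) | CC(O)C1=C(C)CCCC1(C)C | intermediate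
3 | 1-(2,6,6-trimethylcyclohex-1-en-1-yl)ethan-1-one | CC(=O)C1=C(C)CCCC1(C)C | intermediate
4 | tert-butyldimethyl{[1-(2,6,6-trimethylcyclohex-1-en-1-yl)ethenyl]oxy}silane | C=C(O[Si](C)(C)C(C)(C)C)C1=C(C)CCCC1(C)C | intermediate
5 | mono-tert-butyl fumarate | CC(C)(C)OC(=O)/C=C/C(=O)O | starting material
6 | (S)-4-benzyloxazolidin-2-one | O=C1N[C@@H](Cc2ccccc2)CO1 | starting material
7 | (E)-4-tert-butoxy-4-oxobut-2-enoic pivalic anhydride | CC(C)(C)OC(=O)/C=C/C(=O)OC(=O)C(C)(C)C | intermediate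
8 | tert-butyl (E)-4-[(S)-4-benzyl-2-oxooxazolidin-3-yl]-4-oxobut-2-enoate | CC(C)(C)OC(=O)/C=C/C(=O)N1[C@@H](Cc2ccccc2)COC1=O | intermediate
9 | tert-butyl (1R,2S,8aS)-1-[(S)-4-benzyl-2-oxooxazolidine-3-carbonyl]-4-[(tert-butyldimethylsilyl)oxy]-5,5,8a-trimethyl-1,2,3,5,6,7,8,8a-octahydronaphthalene-2-carboxylate | CC(C)(C)OC(=O)[C@H]1CC(O[Si](C)(C)C(C)(C)C)=C2C(C)(C)CCC[C@@]2(C)[C@@H]1C(=O)N3[C@@H](Cc4ccccc4)COC3=O | intermediate
10 | tert-butyl (1R,2S,8aS)-4-[(tert-butyldimethylsilyl)oxy]-1-(hydroxymethyl)-5,5,8a-trimethyl-1,2,3,5,6,7,8,8a-octahydronaphthalene-2-carboxylate | CC(C)(C)OC(=O)[C@H]1CC(O[Si](C)(C)C(C)(C)C)=C2C(C)(C)CCC[C@@]2(C)[C@@H]1CO | intermediate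
11 | tert-butyl (1R,2S,8aS)-4-[(tert-butyldimethylsilyl)oxy]-1-formyl-5,5,8a-trimethyl-1,2,3,5,6,7,8,8a-octahydronaphthalene-2-carboxylate | CC(C)(C)OC(=O)[C@H]1CC(O[Si](C)(C)C(C)(C)C)=C2C(C)(C)CCC[C@@]2(C)[C@@H]1C=O | intermediate
12 | tert-butyl (1R,2S,8aS)-4-[(tert-butyldimethylsilyl)oxy]-1-ethenyl-5,5,8a-trimethyl-1,2,3,5,6,7,8,8a-octahydronaphthalene-2-carboxylate | CC(C)(C)OC(=O)[C@H]1CC(O[Si](C)(C)C(C)(C)C)=C2C(C)(C)CCC[C@@]2(C)[C@@H]1C=C | intermediate
13 | tetrabutylammonium C5=C6 enolate of 14 | CC(C)(C)OC(=O)[C@H]1CC([O-])=C2C(C)(C)CCC[C@@]2(C)[C@@H]1C=C.CCCC[N+](CCCC)(CCCC)CCCC | intermediate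
14 | tert-butyl (1R,2S,4aR,8aS)-1-ethenyl-5,5,8a-trimethyl-4-oxodecahydronaphthalene-2-carboxylate | CC(C)(C)OC(=O)[C@H]1CC(=O)[C@@H]2C(C)(C)CCC[C@@]2(C)[C@@H]1C=C | intermediate
15 | potassium C6=C7 enolate of 14 | CC(C)(C)OC(=O)[C@H]1C=C([O-])[C@@H]2C(C)(C)CCC[C@@]2(C)[C@@H]1C=C.[K+] | intermediate
16 | tert-butyl (1R,2R,4aR,8aS)-1-ethenyl-5,5,8a-trimethyl-4-{[(trifluoromethyl)sulfonyl]oxy}-1,2,4a,5,6,7,8,8a-octahydronaphthalene-2-carboxylate | CC(C)(C)OC(=O)[C@H]1C=C(OS(=O)(=O)C(F)(F)F)[C@@H]2C(C)(C)CCC[C@@]2(C)[C@@H]1C=C | intermediate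
17 | tert-butyl (1R,2S,4aR,8aS)-1-ethenyl-5,5,8a-trimethyl-1,2,4a,5,6,7,8,8a-octahydronaphthalene-2-carboxylate | CC(C)(C)OC(=O)[C@H]1C=C[C@@H]2C(C)(C)CCC[C@@]2(C)[C@@H]1C=C | intermediate
18 | 2-(prop-2-yn-1-yloxy)tetrahydro-2H-pyran (racemic) | C#CCOC1CCCCO1 | starting material
19 | lithium acetylide of 18 | [Li]C#CCOC1CCCCO1 | intermediate
20 | tert-butyl 4-[(tetrahydro-2H-pyran-2-yl)oxy]but-2-ynoate (racemic) | CC(C)(C)OC(=O)C#CCOC1CCCCO1 | intermediate
21 | tert-butyl 4-hydroxybut-2-ynoate | CC(C)(C)OC(=O)C#CCO | intermediate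
22 | tert-butyl (Z)-4-hydroxy-3-iodobut-2-enoate | OC/C(I)=C/C(=O)OC(C)(C)C | intermediate
23 | 9-{2-[(1R,2S,4aR,8aS)-2-(tert-butoxycarbonyl)-5,5,8a-trimethyl-1,2,4a,5,6,7,8,8a-octahydronaphthalen-1-yl]ethyl}-9-borabicyclo[3.3.1]nonane | CC(C)(C)OC(=O)[C@H]1C=C[C@@H]2C(C)(C)CCC[C@@]2(C)[C@@H]1CCB3C4CCCC3CCC4 | intermediate
24 | tert-butyl (1R,2S,4aR,8aS)-1-[(3E)-5-tert-butoxy-3-(hydroxymethyl)-5-oxopent-3-en-1-yl]-5,5,8a-trimethyl-1,2,4a,5,6,7,8,8a-octahydronaphthalene-2-carboxylate | OC/C(=C/C(=O)OC(C)(C)C)CC[C@@H]1[C@@H](C(=O)OC(C)(C)C)C=C[C@@H]2C(C)(C)CCC[C@@]12C | intermediate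
25 | tert-butyl (1R,2S,4aR,8aS)-1-[(3E)-3-(acetoxymethyl)-5-tert-butoxy-5-oxopent-3-en-1-yl]-5,5,8a-trimethyl-1,2,4a,5,6,7,8,8a-octahydronaphthalene-2-carboxylate | CC(=O)OC/C(=C/C(=O)OC(C)(C)C)CC[C@@H]1[C@@H](C(=O)OC(C)(C)C)C=C[C@@H]2C(C)(C)CCC[C@@]12C | intermediate
26 | (1R,2S,4aR,8aS)-1-[(3E)-3-(acetoxymethyl)-4-carboxybut-3-en-1-yl]-5,5,8a-trimethyl-1,2,4a,5,6,7,8,8a-octahydronaphthalene-2-carboxylic acid | CC(=O)OC/C(=C/C(=O)O)CC[C@@H]1[C@@H](C(=O)O)C=C[C@@H]2C(C)(C)CCC[C@@]12C | target

Total step count: 17.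
Longest linear sequence: 13 steps (steps 1–3, 5–11, 15–17).

Steps most likely to fail

Step 5. The cycloaddition may close with the chelated imide beneath the diene (endo) instead of away from it. That would set C10 with the wrong relationship to C8 and C9. It may also stop after the first C7–C8 bond at the congested, twisted C10 terminus. The fallback sets out from 4 and 5 and returns at 11. Acid 5 is coupled with commercial (R)-4-benzyloxazolidin-2-one as in step 4 to give tert-butyl (E)-4-[(R)-4-benzyl-2-oxooxazolidin-3-yl]-4-oxobut-2-enoate F1. With 4 and Et2AlCl, the imide-endo mode should then give the (8R,9S,10S) adduct tert-butyl (1S,2R,8aS)-1-[(R)-4-benzyl-2-oxooxazolidine-3-carbonyl]-4-[(tert-butyldimethylsilyl)oxy]-5,5,8a-trimethyl-1,2,3,5,6,7,8,8a-octahydronaphthalene-2-carboxylate F2, in which C10 is correct and C8 and C9 are both inverted. LiBH4 reduction gives the alcohol tert-butyl (1S,2R,8aS)-4-[(tert-butyldimethylsilyl)oxy]-1-(hydroxymethyl)-5,5,8a-trimethyl-1,2,3,5,6,7,8,8a-octahydronaphthalene-2-carboxylate F3. Parikh–Doering oxidation gives the aldehyde tert-butyl (1S,2R,8aS)-4-[(tert-butyldimethylsilyl)oxy]-1-formyl-5,5,8a-trimethyl-1,2,3,5,6,7,8,8a-octahydronaphthalene-2-carboxylate F4. KOtBu in t-BuOH/THF then equilibrates C9 through the aldehyde enolate and C8 through the ester enolate. Because F4 holds the C17 ester syn-diaxial to the C10 methyl, the equilibrium should drain to the all-equatorial 8,9-trans isomer, which is 11.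

Step 6. Hydride may attack the ring carbonyl of the auxiliary and open the oxazolidinone, because the exocyclic carbonyl C11 sits between tertiary C8 and quaternary C10; reduction may also be incomplete. The fallback sets out from 9 and returns at 11, bypassing 10 and step 7. Lithium ethanethiolate (EtSH, n-BuLi, THF, 0 °C), which attacks hindered imides at the exocyclic carbonyl, should give the thioester tert-butyl (1R,2S,8aS)-4-[(tert-butyldimethylsilyl)oxy]-1-[(ethylsulfanyl)carbonyl]-5,5,8a-trimethyl-1,2,3,5,6,7,8,8a-octahydronaphthalene-2-carboxylate F5. Fukuyama reduction (Et3SiH, Pd on carbon, acetone, rt) then gives aldehyde 11 directly.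

Step 15. Transmetalation of the β-branched B-alkyl borane may be slow, so that protodeboronation competes, or the iodo enoate may lose its geometry under palladium. The fallback sets out from 17 and returns at 24; it keeps the hydroboration but replaces the boron coupling by a Negishi coupling.
- Borane 23, made as before, is oxidised with NaBO3·4H2O to tert-butyl (1R,2S,4aR,8aS)-1-(2-hydroxyethyl)-5,5,8a-trimethyl-1,2,4a,5,6,7,8,8a-octahydronaphthalene-2-carboxylate F6.
- I2, PPh3 and imidazole (Appel-type iodination) give tert-butyl (1R,2S,4aR,8aS)-1-(2-iodoethyl)-5,5,8a-trimethyl-1,2,4a,5,6,7,8,8a-octahydronaphthalene-2-carboxylate F7.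
- Zinc insertion (Zn dust, LiCl, THF) gives {2-[(1R,2S,4aR,8aS)-2-(tert-butoxycarbonyl)-5,5,8a-trimethyl-1,2,4a,5,6,7,8,8a-octahydronaphthalen-1-yl]ethyl}zinc iodide F8.
- Iodide 22 is silylated (TBSCl, imidazole) to tert-butyl (Z)-4-[(tert-butyldimethylsilyl)oxy]-3-iodobut-2-enoate F9.
- Negishi coupling of F8 with F9 (Pd(OAc)2, SPhos, THF, rt) should give tert-butyl (1R,2S,4aR,8aS)-1-{(3E)-5-tert-butoxy-3-{[(tert-butyldimethylsilyl)oxy]methyl}-5-oxopent-3-en-1-yl}-5,5,8a-trimethyl-1,2,4a,5,6,7,8,8a-octahydronaphthalene-2-carboxylate F10.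
- HF·pyridine in THF then frees the hydroxyl and gives 24.

Further compounds
F1 | step 5 | tert-butyl (E)-4-[(R)-4-benzyl-2-oxooxazolidin-3-yl]-4-oxobut-2-enoate | CC(C)(C)OC(=O)/C=C/C(=O)N1[C@H](Cc2ccccc2)COC1=O
F2 | step 5 | tert-butyl (1S,2R,8aS)-1-[(R)-4-benzyl-2-oxooxazolidine-3-carbonyl]-4-[(tert-butyldimethylsilyl)oxy]-5,5,8a-trimethyl-1,2,3,5,6,7,8,8a-octahydronaphthalene-2-carboxylate | CC(C)(C)OC(=O)[C@@H]1CC(O[Si](C)(C)C(C)(C)C)=C2C(C)(C)CCC[C@@]2(C)[C@H]1C(=O)N3[C@H](Cc4ccccc4)COC3=O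
F3 | step 5 | tert-butyl (1S,2R,8aS)-4-[(tert-butyldimethylsilyl)oxy]-1-(hydroxymethyl)-5,5,8a-trimethyl-1,2,3,5,6,7,8,8a-octahydronaphthalene-2-carboxylate | CC(C)(C)OC(=O)[C@@H]1CC(O[Si](C)(C)C(C)(C)C)=C2C(C)(C)CCC[C@@]2(C)[C@H]1CO
F4 | step 5 | tert-butyl (1S,2R,8aS)-4-[(tert-butyldimethylsilyl)oxy]-1-formyl-5,5,8a-trimethyl-1,2,3,5,6,7,8,8a-octahydronaphthalene-2-carboxylate | CC(C)(C)OC(=O)[C@@H]1CC(O[Si](C)(C)C(C)(C)C)=C2C(C)(C)CCC[C@@]2(C)[C@H]1C=O
F5 | step 6 | tert-butyl (1R,2S,8aS)-4-[(tert-butyldimethylsilyl)oxy]-1-[(ethylsulfanyl)carbonyl]-5,5,8a-trimethyl-1,2,3,5,6,7,8,8a-octahydronaphthalene-2-carboxylate | CC(C)(C)OC(=O)[C@H]1CC(O[Si](C)(C)C(C)(C)C)=C2C(C)(C)CCC[C@@]2(C)[C@@H]1C(=O)SCC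
F6 | step 15 | tert-butyl (1R,2S,4aR,8aS)-1-(2-hydroxyethyl)-5,5,8a-trimethyl-1,2,4a,5,6,7,8,8a-octahydronaphthalene-2-carboxylate | CC(C)(C)OC(=O)[C@H]1C=C[C@@H]2C(C)(C)CCC[C@@]2(C)[C@@H]1CCO
F7 | step 15 | tert-butyl (1R,2S,4aR,8aS)-1-(2-iodoethyl)-5,5,8a-trimethyl-1,2,4a,5,6,7,8,8a-octahydronaphthalene-2-carboxylate | CC(C)(C)OC(=O)[C@H]1C=C[C@@H]2C(C)(C)CCC[C@@]2(C)[C@@H]1CCI
F8 | step 15 | {2-[(1R,2S,4aR,8aS)-2-(tert-butoxycarbonyl)-5,5,8a-trimethyl-1,2,4a,5,6,7,8,8a-octahydronaphthalen-1-yl]ethyl}zinc iodide | CC(C)(C)OC(=O)[C@H]1C=C[C@@H]2C(C)(C)CCC[C@@]2(C)[C@@H]1CC[Zn]I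
F9 | step 15 | tert-butyl (Z)-4-[(tert-butyldimethylsilyl)oxy]-3-iodobut-2-enoate | CC(C)(C)[Si](C)(C)OC/C(I)=C/C(=O)OC(C)(C)C
F10 | step 15 | tert-butyl (1R,2S,4aR,8aS)-1-{(3E)-5-tert-butoxy-3-{[(tert-butyldimethylsilyl)oxy]methyl}-5-oxopent-3-en-1-yl}-5,5,8a-trimethyl-1,2,4a,5,6,7,8,8a-octahydronaphthalene-2-carboxylate | CC(C)(C)[Si](C)(C)OC/C(=C/C(=O)OC(C)(C)C)CC[C@@H]1[C@@H](C(=O)OC(C)(C)C)C=C[C@@H]2C(C)(C)CCC[C@@]12C
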